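## Retrosynthetic overview

1. Locants are germacranolide locants (C6 lactone carbinol, C7 ring fusion, C8 free carbinol, C14/C15 the ester-bearing CH2 groups). The ten-membered ring is opened at the C4=C5 alkene, to be closed last by ring-closing metathesis of vinyl lactone 35.
2. The C8 carbinol comes from its 8S epimer by Mitsunobu inversion. The C7–C8 bond is made by an intermolecular zinc Barbier allylation of aldehyde 30 with bromomethyl butenolide 10, which also creates the α-methylene lactone and sets C7.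
3. Butenolide 10 (C6 stereocentre) comes from the L-glutamic-acid-derived lactone 1 by methylenation, selenenylation/hydroxymethylation, selenoxide elimination and bromination.
4. Aldehyde 30 comes from 2-methylidenepropane-1,3-diol by Johnson–Claisen rearrangement and Horner–Wadsworth–Emmons olefination (E-alkene), with orthogonal protection to place isobutyrate on C14 and acetate on C15.
5. Ring order: the γ-lactone is carried from 1 throughout; the ten-membered carbocycle is formed last.

Assumption: the zinc allylation follows the closed chair transition state usual for 3-(bromomethyl)butenolides and gives the 7,8-anti (8S) alcohol, so C8 is inverted in step 19.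

## Route

Step 1
Reactants: 1 (S)-5-(hydroxymethyl)dihydrofuran-2(3H)-one
Product: 2 (S)-5-oxotetrahydrofuran-2-carbaldehyde
Conditions: Dess–Martin periodinane, CH2Cl2, 0 °C → rt; filtered, used crude
Reagents that add atoms: none
Why: Dess–Martin oxidation takes the primary alcohol to the aldehyde under neutral, non-aqueous conditions that do not epimerise the adjacent lactone stereocentre.

Step 2
Reactants: 2 (S)-5-oxotetrahydrofuran-2-carbaldehyde
Product: 3 (S)-5-ethenyldihydrofuran-2(3H)-one
Conditions: Ph3PCH3Br, KN(SiMe3)2, THF, 0 °C; then 2, −78 → 0 °C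
Reagents that add atoms: methyltriphenylphosphonium bromide, C[P+](c1ccccc1)(c1ccccc1)c1ccccc1.[Br-]
Why: Wittig methylenation with the non-stabilised ylide at low temperature is faster than enolisation of the α-acyloxy aldehyde, so the future C5 vinyl carbon is installed with the C6 stereocentre intact.

Step 3
Reactants: 3 (S)-5-ethenyldihydrofuran-2(3H)-one
Product: 5 (5S)-5-ethenyl-3-(phenylselanyl)dihydrofuran-2(3H)-one (C3 epimers), via lithium lactone enolate 4 (not isolated)
Conditions: LiN(i-Pr)2, THF, −78 °C; then PhSeBr, −78 °C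
Reagents that add atoms: phenylselanyl bromide, Br[Se]c1ccccc1
Why: Kinetic lactone enolate formation followed by α-selenenylation touches only the α-carbon; the new C3 centre is an inconsequential epimer mixture and the γ-stereocentre is not acidic.

Step 4
Reactants: 5 (5S)-5-ethenyl-3-(phenylselanyl)dihydrofuran-2(3H)-one
Product: 7 (5S)-5-ethenyl-3-(hydroxymethyl)-3-(phenylselanyl)dihydrofuran-2(3H)-one (C3 epimers), via lithium selanyl enolate 6 (not isolated)
Conditions: LiN(i-Pr)2, THF, −78 °C; then CH2O (gas from cracked paraformaldehyde), −78 → −40 °C; AcOH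
Reagents that add atoms: formaldehyde, C=O
Why: The selenium-stabilised enolate undergoes aldol addition to monomeric formaldehyde, introducing the future C13 carbon; the quaternary C3 centre is again an inconsequential mixture.

Step 5
Reactants: 7 (5S)-5-ethenyl-3-(hydroxymethyl)-3-(phenylselanyl)dihydrofuran-2(3H)-one
Product: 9 (R)-5-ethenyl-3-(hydroxymethyl)furan-2(5H)-one, via selenoxide 8 (not isolated)
Conditions: 30% H2O2, pyridine, CH2Cl2, 0 °C → rt
Reagents that add atoms: none
Why: Selenide oxidation and selenoxide syn-elimination take a ring C4–H rather than a carbinol C–H (selenoxides avoid forming enols), giving only the endocyclic butenolide; the stereocentre is untouched and is R only because the CIP priorities change.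

Step 6
Reactants: 9 (R)-5-ethenyl-3-(hydroxymethyl)furan-2(5H)-one
Product: 10 (R)-3-(bromomethyl)-5-ethenylfuran-2(5H)-one
Conditions: CBr4, PPh3, CH2Cl2, 0 °C
Reagents that add atoms: tetrabromomethane, BrC(Br)(Br)Br
Why: Appel bromination converts the primary allylic alcohol to the bromide under neutral conditions that do not deprotonate the doubly activated γ-hydrogen.

Step 7
Reactants: 11 2-methylidenepropane-1,3-diol
Product: 13 2-{[(4-methoxybenzyl)oxy]methyl}prop-2-en-1-ol, via monosodium alkoxide 12 (not isolated)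
Conditions: NaH (1.0 equiv), THF, 0 °C; then 4-methoxybenzyl chloride, Bu4NI (cat.), rt
Reagents that add atoms: 4-methoxybenzyl chloride, COc1ccc(CCl)cc1
Why: Williamson etherification of the monosodium alkoxide of the symmetrical diol gives mainly the mono-ether, separable from diol and bis-ether, and marks the future C15 oxygen.

Step 8
Reactants: 13 2-{[(4-methoxybenzyl)oxy]methyl}prop-2-en-1-ol
Product: 16 ethyl 4-{[(4-methoxybenzyl)oxy]methyl}pent-4-enoate, via mixed orthoester 14 (not isolated), via ketene acetal 15 (not isolated)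
Conditions: MeC(OEt)3, EtCO2H (cat.), 140 °C, EtOH distilled off
Reagents that add atoms: triethyl orthoacetate, CCOC(C)(OCC)OCC
Why: In the Johnson–Claisen rearrangement, acid-catalysed exchange and loss of ethanol give the ketene acetal, whose [3,3]-sigmatropic shift adds C1–C2 and regenerates the 1,1-disubstituted C4 alkene.

Step 9
Reactants: 16 ethyl 4-{[(4-methoxybenzyl)oxy]methyl}pent-4-enoate
Product: 18 4-{[(4-methoxybenzyl)oxy]methyl}pent-4-enal, via aluminium hemiacetal 17 (not isolated)
Conditions: i-Bu2AlH (1.05 equiv), CH2Cl2, −78 °C; then MeOH, aq. potassium sodium tartrate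
Reagents that add atoms: none
Why: Low-temperature half-reduction of the ester stops at the tetrahedral aluminium hemiacetal, which releases the C1 aldehyde only on work-up.

Step 10
Reactants: 19 triethyl phosphonoacetate; 20 (2-bromoethoxy)(tert-butyl)dimethylsilane
Product: 22 ethyl 4-[(tert-butyldimethylsilyl)oxy]-2-(diethoxyphosphoryl)butanoate (racemic), via sodium phosphonoacetate anion 21 (not isolated)
Conditions: NaH, DMF, 0 °C; then 20, NaI (cat.), 60 °C
Reagents that add atoms: none
Why: SN2 C-alkylation of the stabilised phosphonoacetate anion by the primary bromide (iodide-catalysed) attaches the protected C8–C9 unit to the future C10.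

Step 11
Reactants: 22 ethyl 4-[(tert-butyldimethylsilyl)oxy]-2-(diethoxyphosphoryl)butanoate; 18 4-{[(4-methoxybenzyl)oxy]methyl}pent-4-enal
Product: 24 ethyl (2E)-2-{2-[(tert-butyldimethylsilyl)oxy]ethyl}-6-{[(4-methoxybenzyl)oxy]methyl}hepta-2,6-dienoate, via sodium phosphonate anion 23 (not isolated)
Conditions: NaH, THF, 0 °C; then 18, 0 °C → rt
Reagents that add atoms: none
Why: Horner–Wadsworth–Emmons olefination under equilibrating conditions places the ester (C14) trans to the C2 chain, which is the required C1=C10 geometry; the minor Z isomer is removed by chromatography.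

Step 12
Reactants: 24 ethyl (2E)-2-{2-[(tert-butyldimethylsilyl)oxy]ethyl}-6-{[(4-methoxybenzyl)oxy]methyl}hepta-2,6-dienoate
Product: 25 (2E)-2-{2-[(tert-butyldimethylsilyl)oxy]ethyl}-6-{[(4-methoxybenzyl)oxy]methyl}hepta-2,6-dien-1-ol
Conditions: i-Bu2AlH (2.5 equiv), CH2Cl2, −78 → 0 °C; aq. potassium sodium tartrate
Reagents that add atoms: none
Why: 1,2-Reduction of the conjugated ester gives the C14 allylic alcohol with the alkene geometry retained and both ethers untouched.

Step 13
Reactants: 25 (2E)-2-{2-[(tert-butyldimethylsilyl)oxy]ethyl}-6-{[(4-methoxybenzyl)oxy]methyl}hepta-2,6-dien-1-ol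
Product: 26 (2E)-2-{2-[(tert-butyldimethylsilyl)oxy]ethyl}-6-{[(4-methoxybenzyl)oxy]methyl}hepta-2,6-dien-1-yl 2-methylpropanoate
Conditions: (i-PrCO)2O, Et3N, DMAP (cat.), CH2Cl2, 0 °C → rt
Reagents that add atoms: 2-methylpropanoic anhydride, CC(C)C(=O)OC(=O)C(C)C
Why: DMAP-catalysed acylation of the only free hydroxyl installs the C14 isobutyrate.

Step 14
Reactants: 26 (2E)-2-{2-[(tert-butyldimethylsilyl)oxy]ethyl}-6-{[(4-methoxybenzyl)oxy]methyl}hepta-2,6-dien-1-yl 2-methylpropanoate
Product: 27 (2E)-2-{2-[(tert-butyldimethylsilyl)oxy]ethyl}-6-(hydroxymethyl)hepta-2,6-dien-1-yl 2-methylpropanoate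
Conditions: DDQ, CH2Cl2/pH 7 buffer (10:1), 0 °C → rt
Reagents that add atoms: none
Why: Oxidative cleavage of the electron-rich 4-methoxybenzyl ether by DDQ frees the C15 hydroxyl while the silyl ether, the ester and the alkenes are inert.

Step 15
Reactants: 27 (2E)-2-{2-[(tert-butyldimethylsilyl)oxy]ethyl}-6-(hydroxymethyl)hepta-2,6-dien-1-yl 2-methylpropanoate
Product: 28 (2E)-6-(acetoxymethyl)-2-{2-[(tert-butyldimethylsilyl)oxy]ethyl}hepta-2,6-dien-1-yl 2-methylpropanoate
Conditions: Ac2O, Et3N, DMAP (cat.), CH2Cl2, 0 °C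
Reagents that add atoms: acetic anhydride, CC(=O)OC(C)=O
Why: DMAP-catalysed acetylation of the only free hydroxyl installs the C15 acetate.

Step 16
Reactants: 28 (2E)-6-(acetoxymethyl)-2-{2-[(tert-butyldimethylsilyl)oxy]ethyl}hepta-2,6-dien-1-yl 2-methylpropanoate
Product: 29 (2E)-6-(acetoxymethyl)-2-(2-hydroxyethyl)hepta-2,6-dien-1-yl 2-methylpropanoate
Conditions: HF·pyridine, THF/pyridine, 0 °C → rt
Reagents that add atoms: none
Why: Buffered fluoride desilylation frees the C8 primary alcohol without ester cleavage or acyl migration.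

Step 17
Reactants: 29 (2E)-6-(acetoxymethyl)-2-(2-hydroxyethyl)hepta-2,6-dien-1-yl 2-methylpropanoate
Product: 30 (2E)-6-(acetoxymethyl)-2-(2-oxoethyl)hepta-2,6-dien-1-yl 2-methylpropanoate
Conditions: Dess–Martin periodinane, pyridine, CH2Cl2, 0 °C; used at once
Reagents that add atoms: none
Why: Buffered Dess–Martin oxidation gives the β,γ-unsaturated aldehyde without moving the C1=C10 alkene into conjugation.

Step 18
Reactants: 10 (R)-3-(bromomethyl)-5-ethenylfuran-2(5H)-one; 30 (2E)-6-(acetoxymethyl)-2-(2-oxoethyl)hepta-2,6-dien-1-yl 2-methylpropanoate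
Product: 32 (2E)-6-(acetoxymethyl)-2-{(2S)-2-[(2R,3R)-2-ethenyl-4-methylidene-5-oxotetrahydrofuran-3-yl]-2-hydroxyethyl}hepta-2,6-dien-1-yl 2-methylpropanoate, via allylzinc bromide 31 (not isolated)
Conditions: Zn dust, THF/sat. aq. NH4Cl (2:1), 0 °C → rt
Reagents that add atoms: none
Why: In this Barbier carbonyl allylation the allylzinc adds through its ring γ-carbon in a chair Zimmerman–Traxler transition state, anti to the C6 vinyl group (C7 R, trans lactone) and with the aldehyde chain equatorial (7,8-anti, C8 S), unveiling the α-methylene lactone in a near-neutral medium that spares the esters.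

Step 19
Reactants: 32 (2E)-6-(acetoxymethyl)-2-{(2S)-2-[(2R,3R)-2-ethenyl-4-methylidene-5-oxotetrahydrofuran-3-yl]-2-hydroxyethyl}hepta-2,6-dien-1-yl 2-methylpropanoate
Product: 33 (2E)-6-(acetoxymethyl)-2-{(2R)-2-[(chloroacetyl)oxy]-2-[(2R,3R)-2-ethenyl-4-methylidene-5-oxotetrahydrofuran-3-yl]ethyl}hepta-2,6-dien-1-yl 2-methylpropanoate
Conditions: ClCH2CO2H, PPh3, DIAD, toluene, 0 °C → rt
Reagents that add atoms: chloroacetic acid, OC(=O)CCl
Why: In the Mitsunobu reaction the C8 oxyphosphonium ion is displaced by chloroacetate (an acidic nucleophile suited to hindered secondary alcohols) with SN2 inversion, turning 8S into the required 8R while C6 and C7 are untouched.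

Step 20
Reactants: 33 (2E)-6-(acetoxymethyl)-2-{(2R)-2-[(chloroacetyl)oxy]-2-[(2R,3R)-2-ethenyl-4-methylidene-5-oxotetrahydrofuran-3-yl]ethyl}hepta-2,6-dien-1-yl 2-methylpropanoate
Product: 35 (2E)-6-(acetoxymethyl)-2-{(2R)-2-[(2R,3R)-2-ethenyl-4-methylidene-5-oxotetrahydrofuran-3-yl]-2-hydroxyethyl}hepta-2,6-dien-1-yl 2-methylpropanoate, via isothiouronium chloride 34 (not isolated)
Conditions: thiourea, NaHCO3, EtOH/THF, 40 °C
Reagents that add atoms: none
Why: Thiourea S-alkylates only the chloroacetate and the isothiouronium nitrogen then cyclises onto that ester carbonyl, releasing the C8 alcohol with retention under buffered conditions that leave the acetate, the isobutyrate and the α-methylene lactone alone.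

Step 21
Reactants: 35 (2E)-6-(acetoxymethyl)-2-{(2R)-2-[(2R,3R)-2-ethenyl-4-methylidene-5-oxotetrahydrofuran-3-yl]-2-hydroxyethyl}hepta-2,6-dien-1-yl 2-methylpropanoate
Product: 36 (3aR,4R,6E,10E,11aR)-10-(acetoxymethyl)-4-hydroxy-6-[(2-methylpropanoyloxy)methyl]-3-methylidene-3a,4,5,8,9,11a-hexahydrocyclodeca[b]furan-2(3H)-one (target)
Conditions: RuCl2(H2IMes)(=CH-C6H4-2-O-i-Pr) (second-generation Hoveyda–Grubbs catalyst, 10 mol%), 1,4-benzoquinone (cat.), toluene (1 mM), 80 °C
Reagents that add atoms: none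
Why: In this ring-closing metathesis the catalyst loads on the monosubstituted vinyl group and closes onto the 1,1-disubstituted alkene with loss of ethene; the trans-fused lactone and the ring-cis C1=C10 alkene pre-fold the chain, and the ten-membered ring should favour the less strained ring-cis C4=C5 alkene (E by CIP); no stereocentre is formed.

## Compound list

1 | (S)-5-(hydroxymethyl)dihydrofuran-2(3H)-one | O=C1CC[C@@H](CO)O1 | starting material
2 | (S)-5-oxotetrahydrofuran-2-carbaldehyde | O=C1CC[C@@H](C=O)O1 | intermediate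
3 | (S)-5-ethenyldihydrofuran-2(3H)-one | O=C1CC[C@@H](C=C)O1 | intermediate
4 | lithium enolate of 3 (not isolated) | [Li]OC1=CC[C@@H](C=C)O1 | intermediate
5 | (5S)-5-ethenyl-3-(phenylselanyl)dihydrofuran-2(3H)-one, C3 epimers | O=C1C([Se]c2ccccc2)C[C@@H](C=C)O1 | intermediate
6 | lithium enolate of 5 (not isolated) | [Li]OC1=C([Se]c2ccccc2)C[C@@H](C=C)O1 | intermediate
7 | (5S)-5-ethenyl-3-(hydroxymethyl)-3-(phenylselanyl)dihydrofuran-2(3H)-one, C3 epimers | O=C1C(CO)([Se]c2ccccc2)C[C@@H](C=C)O1 | intermediate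
8 | (5S)-5-ethenyl-3-(hydroxymethyl)-3-(phenylseleninyl)dihydrofuran-2(3H)-one, selenoxide (not isolated) | O=C1C(CO)([Se](=O)c2ccccc2)C[C@@H](C=C)O1 | intermediate
9 | (R)-5-ethenyl-3-(hydroxymethyl)furan-2(5H)-one | O=C1C(CO)=C[C@@H](C=C)O1 | intermediate
10 | (R)-3-(bromomethyl)-5-ethenylfuran-2(5H)-one | O=C1C(CBr)=C[C@@H](C=C)O1 | intermediate
11 | 2-methylidenepropane-1,3-diol | C=C(CO)CO | starting material
12 | monosodium alkoxide of 11 (not isolated) | C=C(CO)C[O-].[Na+] | intermediate
13 | 2-{[(4-methoxybenzyl)oxy]methyl}prop-2-en-1-ol | C=C(CO)COCc1ccc(OC)cc1 | intermediate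
14 | mixed orthoester, 13 O-bound to C(CH3)(OEt)2 (not isolated) | CCOC(C)(OCC)OCC(=C)COCc1ccc(OC)cc1 | intermediate
15 | ketene acetal, 1-ethoxyethenyl ether of 13 (not isolated) | C=C(OCC)OCC(=C)COCc1ccc(OC)cc1 | intermediate
16 | ethyl 4-{[(4-methoxybenzyl)oxy]methyl}pent-4-enoate | CCOC(=O)CCC(=C)COCc1ccc(OC)cc1 | intermediate
17 | diisobutylaluminium ethyl hemiacetal of 18 (not isolated) | CCOC(CCC(=C)COCc1ccc(OC)cc1)O[Al](CC(C)C)CC(C)C | intermediate
18 | 4-{[(4-methoxybenzyl)oxy]methyl}pent-4-enal | O=CCCC(=C)COCc1ccc(OC)cc1 | intermediate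
19 | triethyl phosphonoacetate | CCOC(=O)CP(=O)(OCC)OCC | starting material
20 | (2-bromoethoxy)(tert-butyl)dimethylsilane | CC(C)(C)[Si](C)(C)OCCBr | starting material
21 | sodium salt (carbanion) of 19 (not isolated) | CCOC(=O)[CH-]P(=O)(OCC)OCC.[Na+] | intermediate
22 | ethyl 4-[(tert-butyldimethylsilyl)oxy]-2-(diethoxyphosphoryl)butanoate, racemic | CCOC(=O)C(CCO[Si](C)(C)C(C)(C)C)P(=O)(OCC)OCC | intermediate
23 | sodium salt (carbanion) of 22 (not isolated) | CCOC(=O)[C-](CCO[Si](C)(C)C(C)(C)C)P(=O)(OCC)OCC.[Na+] | intermediate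
24 | ethyl (2E)-2-{2-[(tert-butyldimethylsilyl)oxy]ethyl}-6-{[(4-methoxybenzyl)oxy]methyl}hepta-2,6-dienoate | CCOC(=O)/C(CCO[Si](C)(C)C(C)(C)C)=C/CCC(=C)COCc1ccc(OC)cc1 | intermediate
25 | (2E)-2-{2-[(tert-butyldimethylsilyl)oxy]ethyl}-6-{[(4-methoxybenzyl)oxy]methyl}hepta-2,6-dien-1-ol | OC/C(CCO[Si](C)(C)C(C)(C)C)=C/CCC(=C)COCc1ccc(OC)cc1 | intermediate
26 | (2E)-2-{2-[(tert-butyldimethylsilyl)oxy]ethyl}-6-{[(4-methoxybenzyl)oxy]methyl}hepta-2,6-dien-1-yl 2-methylpropanoate | CC(C)C(=O)OC/C(CCO[Si](C)(C)C(C)(C)C)=C/CCC(=C)COCc1ccc(OC)cc1 | intermediate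
27 | (2E)-2-{2-[(tert-butyldimethylsilyl)oxy]ethyl}-6-(hydroxymethyl)hepta-2,6-dien-1-yl 2-methylpropanoate | CC(C)C(=O)OC/C(CCO[Si](C)(C)C(C)(C)C)=C/CCC(=C)CO | intermediate
28 | (2E)-6-(acetoxymethyl)-2-{2-[(tert-butyldimethylsilyl)oxy]ethyl}hepta-2,6-dien-1-yl 2-methylpropanoate | CC(C)C(=O)OC/C(CCO[Si](C)(C)C(C)(C)C)=C/CCC(=C)COC(C)=O | intermediate
29 | (2E)-6-(acetoxymethyl)-2-(2-hydroxyethyl)hepta-2,6-dien-1-yl 2-methylpropanoate | CC(C)C(=O)OC/C(CCO)=C/CCC(=C)COC(C)=O | intermediate
30 | (2E)-6-(acetoxymethyl)-2-(2-oxoethyl)hepta-2,6-dien-1-yl 2-methylpropanoate | CC(C)C(=O)OC/C(CC=O)=C/CCC(=C)COC(C)=O | intermediate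
31 | bromo{[(5R)-5-ethenyl-2-oxo-2,5-dihydrofuran-3-yl]methyl}zinc (not isolated) | Br[Zn]CC1=C[C@@H](C=C)OC1=O | intermediate
32 | (2E)-6-(acetoxymethyl)-2-{(2S)-2-[(2R,3R)-2-ethenyl-4-methylidene-5-oxotetrahydrofuran-3-yl]-2-hydroxyethyl}hepta-2,6-dien-1-yl 2-methylpropanoate (6R,7R,8S) | C=C1C(=O)O[C@H](C=C)[C@H]1[C@@H](O)C/C(COC(=O)C(C)C)=C\CCC(=C)COC(C)=O | intermediate
33 | (2E)-6-(acetoxymethyl)-2-{(2R)-2-[(chloroacetyl)oxy]-2-[(2R,3R)-2-ethenyl-4-methylidene-5-oxotetrahydrofuran-3-yl]ethyl}hepta-2,6-dien-1-yl 2-methylpropanoate (6R,7R,8R) | C=C1C(=O)O[C@H](C=C)[C@H]1[C@H](OC(=O)CCl)C/C(COC(=O)C(C)C)=C\CCC(=C)COC(C)=O | intermediate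
34 | S-alkylisothiouronium chloride of 33, ClCH2 replaced by (H2N)2C–S–CH2 cation (not isolated) | C=C1C(=O)O[C@H](C=C)[C@H]1[C@H](OC(=O)CSC(N)=[NH2+])C/C(COC(=O)C(C)C)=C\CCC(=C)COC(C)=O.[Cl-] | intermediate
35 | (2E)-6-(acetoxymethyl)-2-{(2R)-2-[(2R,3R)-2-ethenyl-4-methylidene-5-oxotetrahydrofuran-3-yl]-2-hydroxyethyl}hepta-2,6-dien-1-yl 2-methylpropanoate (6R,7R,8R) | C=C1C(=O)O[C@H](C=C)[C@H]1[C@H](O)C/C(COC(=O)C(C)C)=C\CCC(=C)COC(C)=O | intermediate
36 | (3aR,4R,6E,10E,11aR)-10-(acetoxymethyl)-4-hydroxy-6-[(2-methylpropanoyloxy)methyl]-3-methylidene-3a,4,5,8,9,11a-hexahydrocyclodeca[b]furan-2(3H)-one | C=C1C(=O)O[C@@H]2/C=C(/COC(C)=O)CC/C=C(/COC(=O)C(C)C)C[C@@H](O)[C@@H]12 | target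

## Step count and risks

Total step count: 21 (butenolide 6, aldehyde 11, union and endgame 4). Longest linear sequence: 14 steps (11 → 36 through steps 7–9 and 11–21).

Most likely to fail, in this order:

Step 21 (ring closure). A trisubstituted alkene has to form inside a strained ten-membered ring; oligomers, the ring-trans isomer or alkene migration caused by the free carbinol can take over. The fallback sets out from 33 and comes back at 36 and changes the order of ring closure and unmasking. The chloroacetate 33, which has no free hydroxyl and a different conformational bias, is cyclised with the same catalyst under high dilution. This gives (3aR,4R,6E,10E,11aR)-10-(acetoxymethyl)-6-[(2-methylpropanoyloxy)methyl]-3-methylidene-2-oxo-2,3,3a,4,5,8,9,11a-octahydrocyclodeca[b]furan-4-yl chloroacetate F1. Thiourea and NaHCO3 in EtOH/THF then convert F1 through its S-alkylisothiouronium chloride F2, which is not isolated, into 36.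

Step 19 (inversion at C8). The alcohol is β-branched and flanked by an allylic CH2 and the lactone CH, so elimination to conjugated dienes can compete with substitution. The fallback sets out from 10 (with 30) and comes back at 35, and removes the need for an inversion. Bromide 10 is stannylated with Bu3SnSnBu3 and Pd(PPh3)4 (cat.) in THF to give (R)-5-ethenyl-3-[(tributylstannyl)methyl]furan-2(5H)-one F3. F3 is added to 30 with BF3·OEt2 in CH2Cl2 at −78 °C. The Lewis-acid-promoted addition runs through an open antiperiplanar transition state that favours the 7,8-syn product, still anti to the vinyl group, so the 8R alcohol 35 is formed directly and steps 18–20 are bypassed.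

Step 18 (fragment union). Aldehyde 30 can slip into conjugation in the aqueous medium, and the small vinyl group may give incomplete facial control over the two new stereocentres. The fallback sets out from 10 and comes back at 32 and uses an isolated allylboron reagent. Bromide 10 is borylated with B2pin2 and Pd2(dba)3 (cat.) in toluene at 50 °C to give (R)-5-ethenyl-3-[(4,4,5,5-tetramethyl-1,3,2-dioxaborolan-2-yl)methyl]furan-2(5H)-one F4. F4 adds to freshly made 30 under anhydrous conditions with Sc(OTf)3 (cat.) in CH2Cl2 at −78 °C. The tight boron chair transition state gives the same anti, trans-lactone product, and aqueous work-up releases 32.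

Further compounds
F1 | step 21 | (3aR,4R,6E,10E,11aR)-10-(acetoxymethyl)-6-[(2-methylpropanoyloxy)methyl]-3-methylidene-2-oxo-2,3,3a,4,5,8,9,11a-octahydrocyclodeca[b]furan-4-yl chloroacetate | C=C1C(=O)O[C@@H]2/C=C(/COC(C)=O)CC/C=C(/COC(=O)C(C)C)C[C@@H](OC(=O)CCl)[C@@H]12
F2 | step 21 | S-alkylisothiouronium chloride of F1 (not isolated) | C=C1C(=O)O[C@@H]2/C=C(/COC(C)=O)CC/C=C(/COC(=O)C(C)C)C[C@@H](OC(=O)CSC(N)=[NH2+])[C@@H]12.[Cl-]
F3 | step 19 | (R)-5-ethenyl-3-[(tributylstannyl)methyl]furan-2(5H)-one | O=C1C(C[Sn](CCCC)(CCCC)CCCC)=C[C@@H](C=C)O1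
F4 | step 18 | (R)-5-ethenyl-3-[(4,4,5,5-tetramethyl-1,3,2-dioxaborolan-2-yl)methyl]furan-2(5H)-one | O=C1C(CB2OC(C)(C)C(C)(C)O2)=C[C@@H](C=C)O1
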